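**Assumption:** commercial (S)-(−)-limonene and (R)-(−)-linalool of high ee are used. Centres that form as mixtures and are destroyed or irrelevant later (epoxide carbons of 2, ozonide carbon of 5, sulfur of 10, orthoester carbon of F1) are left unspecified in the SMILES.

## Retrosynthetic overview

1. The target is two C10 terpene halves. Key disconnection: the C3–C4 σ-bond of the (2E,4E)-dienyl linker, made last by a Mizoroki–Heck alkenylation of the native vinyl group of bromo-oxane 17 with (E)-alkenyl iodide 15, with both C–Br bonds and the free tertiary OH already in place (no olefination and no vinyl–vinyl cross-coupling of two prefunctionalised partners).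
2. 17 comes in one step from (R)-linalool by 6-endo bromoetherification (C6 from the chiral pool).
3. 15 comes from alkyne 13 by Zr-catalysed methylalumination/iodination (sets the E-trisubstituted olefin).
4. The cis-bromohydrin of 13 comes from the trans-diaxial diol of (S)-limonene via cyclic sulfate and bromide (inversion at C2). Isopropenyl serves as equatorial anchor for the stereoconvergent diol formation and is then trimmed to the slim ethynyl group, which tolerates the axial position the trans-fused sulfate demands.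
5. Ring order: the cyclohexane is never built (chiral pool); the oxane is closed in step 8; the two rings are joined in step 9.

## Route

**Step 1**
Reactants: 1 (S)-(−)-limonene
Product: 3 (1R,2R,4S)-1-methyl-4-(prop-1-en-2-yl)cyclohexane-1,2-diol, via epoxide mixture 2 (not isolated)
Conditions: mCPBA (1.0 equiv), NaHCO3, CH2Cl2, 0 °C; then 1% aq H2SO4, THF, 0 °C → rt
Reagents that add atoms: mCPBA, O=C(OO)c1cccc(Cl)c1; water, O
Why: Prilezhaev epoxidation of the more electron-rich trisubstituted alkene gives both 1,2-oxides, and acid hydrolysis is stereoconvergent because Fürst–Plattner trans-diaxial opening with the equatorial isopropenyl anchor sends water to C1 of the cis-oxide and to C2 of the trans-oxide, so C1 (R) and C2 (R) are both set from C4.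

**Step 2**
Reactants: 3 (1R,2R,4S)-1-methyl-4-(prop-1-en-2-yl)cyclohexane-1,2-diol
Product: 4 (1R,2R,4S)-1-methyl-4-(prop-1-en-2-yl)-1,2-bis(triethylsilyloxy)cyclohexane
Conditions: TESOTf (2.5 equiv), 2,6-lutidine, CH2Cl2, −78 → 0 °C
Reagents that add atoms: triethylsilyl triflate, CC[Si](CC)(CC)OS(=O)(=O)C(F)(F)F
Why: Silyl triflate with a hindered base silylates both the secondary and the tertiary hydroxyl (silyl ether protection), so the diol survives ozonolysis and LDA.

**Step 3**
Reactants: 4 (1R,2R,4S)-1-methyl-4-(prop-1-en-2-yl)-1,2-bis(triethylsilyloxy)cyclohexane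
Product: 6 1-[(1S,3R,4R)-4-methyl-3,4-bis(triethylsilyloxy)cyclohexyl]ethan-1-one, via ozonide 5 (not isolated)
Conditions: O3, CH2Cl2, −78 °C; then Me2S, −78 °C → rt
Reagents that add atoms: ozone, [O-][O+]=O
Why: Ozonolysis (Criegee mechanism, reductive work-up) cleaves the only remaining C=C to the methyl ketone without touching the adjacent stereocentre.

**Step 4**
Reactants: 6 1-[(1S,3R,4R)-4-methyl-3,4-bis(triethylsilyloxy)cyclohexyl]ethan-1-one
Product: 9 (1R,2R,4S)-4-ethynyl-1-methylcyclohexane-1,2-diol, via enol phosphate 7 (not isolated), via bis-silyl alkyne 8 (not isolated)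
Conditions: LDA (commercial, 1.1 equiv), THF, −78 °C; ClP(O)(OEt)2, −78 °C → rt; LDA (2.5 equiv), −78 °C → rt; aq NH4Cl; crude + HF·pyridine, THF, 0 °C → rt
Reagents that add atoms: none
Why: Negishi's methyl ketone to alkyne protocol traps the kinetic CH3-side enolate as the enol phosphate, LDA-induced β-elimination gives the terminal alkyne without enolising the ring stereocentre, and fluoride then removes both silyl ethers.

**Step 5**
Reactants: 9 (1R,2R,4S)-4-ethynyl-1-methylcyclohexane-1,2-diol
Product: 11 (3aR,6S,7aR)-6-ethynyl-3a-methylhexahydro-1,3,2-benzodioxathiole 2,2-dioxide (cyclic sulfate of 9), via cyclic sulfite 10 (not isolated)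
Conditions: SOCl2, Et3N, CH2Cl2, 0 °C; then RuCl3·xH2O (1 mol %), NaIO4, MeCN/H2O, 0 °C, 10 min
Reagents that add atoms: thionyl chloride, O=S(Cl)Cl; sodium periodate, [Na+].[O-]I(=O)(=O)=O
Why: Gao–Sharpless cyclic sulfate synthesis; the trans-diol closes to the trans-fused ring by flipping to the di-equatorial chair, which costs little because the ethynyl group (A ≈ 0.4 kcal/mol) takes the axial position, and catalytic RuO4 oxidises S(IV) within minutes, much faster than it attacks the alkyne.

**Step 6**
Reactants: 11 cyclic sulfate of 9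
Product: 13 (1R,2S,4S)-2-bromo-4-ethynyl-1-methylcyclohexan-1-ol, via lithium bromo sulfate 12 (not isolated)
Conditions: LiBr (2 equiv), THF, rt → 45 °C; then conc. H2SO4 (cat.), H2O (1.5 equiv), THF, rt
Reagents that add atoms: lithium bromide, [Li+].[Br-]
Why: SN2 opening of the cyclic sulfate by bromide at the secondary carbon (axial attack on the locked chair, with no anti-periplanar H for E2 and no neighbouring-oxygen epoxide pathway) inverts C2 so that Br ends up cis to the tertiary oxygen, and acid hydrolysis of the sulfate monoester by S–O cleavage retains C1.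

**Step 7**
Reactants: 13 (1R,2S,4S)-2-bromo-4-ethynyl-1-methylcyclohexan-1-ol
Product: 15 (1R,2S,4S)-2-bromo-4-[(1E)-1-iodoprop-1-en-2-yl]-1-methylcyclohexan-1-ol, via alkenylalane 14 (not isolated)
Conditions: Me3Al (4 equiv), Cp2ZrCl2 (0.3 equiv), CH2Cl2, 0 °C → rt; then I2, THF, −30 → 0 °C; Rochelle salt work-up
Reagents that add atoms: trimethylaluminium, C[Al](C)C; iodine, II
Why: Negishi Zr-catalysed carboalumination adds Me–Al syn across the terminal alkyne (Me to the internal carbon) and iodinolysis with retention gives the E-alkenyl iodide, while the tertiary OH is carried as its aluminium alkoxide, which cannot close an epoxide onto the cis C–Br.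

**Step 8**
Reactants: 16 (R)-(−)-linalool
Product: 17 (3S,6R)-3-bromo-6-ethenyl-2,2,6-trimethyloxane
Conditions: TBCO (1.1 equiv), MeNO2, rt, dark; chromatographic separation of the C3 epimers
Reagents that add atoms: 2,4,4,6-tetrabromocyclohexa-2,5-dien-1-one (TBCO), O=C1C(Br)=CC(Br)(Br)C=C1Br
Why: Bromonium-induced 6-endo (Markovnikov) cycloetherification runs through a chair with equatorial Br; C6 comes from (R)-linalool, the new C3 centre forms with little facial bias (about 1:1), and the (3S,6R) isomer (Br trans to vinyl) is separated.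

**Step 9**
Reactants: 15 (1R,2S,4S)-2-bromo-4-[(1E)-1-iodoprop-1-en-2-yl]-1-methylcyclohexan-1-ol; 17 (3S,6R)-3-bromo-6-ethenyl-2,2,6-trimethyloxane (2 equiv)
Product: 18 (1R,2S,4S)-2-bromo-4-[(2E,4E)-5-[(2R,5S)-5-bromo-2,6,6-trimethyloxan-2-yl]penta-2,4-dien-2-yl]-1-methylcyclohexan-1-ol (target)
Conditions: Pd(OAc)2 (10 mol %), n-Bu4NCl, NaHCO3, DMF, 50 °C
Reagents that add atoms: none
Why: Mizoroki–Heck reaction under Jeffery conditions: Pd(0) inserts only into the alkenyl C–I bond (secondary alkyl bromides are inert without electron-rich ligands), syn carbopalladation puts the alkenyl group on the terminal carbon, and β-hydride elimination is possible only away from the quaternary C6, giving the new E-alkene with retention of the iodide geometry and no change at any stereocentre.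

## Compound list

1 | (S)-(−)-limonene, (4S)-1-methyl-4-(prop-1-en-2-yl)cyclohex-1-ene | CC(=C)[C@H]1CCC(C)=CC1 | starting material
2 | (4S)-limonene 1,2-oxide, cis/trans mixture | CC(=C)[C@H]1CCC2(C)OC2C1 | intermediate
3 | (1R,2R,4S)-1-methyl-4-(prop-1-en-2-yl)cyclohexane-1,2-diol | CC(=C)[C@H]1CC[C@@](C)(O)[C@H](O)C1 | intermediate
4 | (1R,2R,4S)-1-methyl-4-(prop-1-en-2-yl)-1,2-bis(triethylsilyloxy)cyclohexane | CC(=C)[C@H]1CC[C@@](C)(O[Si](CC)(CC)CC)[C@H](O[Si](CC)(CC)CC)C1 | intermediate
5 | secondary ozonide of 4 (3-methyl-1,2,4-trioxolan-3-yl in place of isopropenyl; both epimers) | CC2(OCOO2)[C@H]1CC[C@@](C)(O[Si](CC)(CC)CC)[C@H](O[Si](CC)(CC)CC)C1 | intermediate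
6 | 1-[(1S,3R,4R)-4-methyl-3,4-bis(triethylsilyloxy)cyclohexyl]ethan-1-one | CC(=O)[C@H]1CC[C@@](C)(O[Si](CC)(CC)CC)[C@H](O[Si](CC)(CC)CC)C1 | intermediate
7 | diethyl 1-[(1S,3R,4R)-4-methyl-3,4-bis(triethylsilyloxy)cyclohexyl]ethenyl phosphate | C=C(OP(=O)(OCC)OCC)[C@H]1CC[C@@](C)(O[Si](CC)(CC)CC)[C@H](O[Si](CC)(CC)CC)C1 | intermediate
8 | (1R,2R,4S)-4-ethynyl-1-methyl-1,2-bis(triethylsilyloxy)cyclohexane | C#C[C@H]1CC[C@@](C)(O[Si](CC)(CC)CC)[C@H](O[Si](CC)(CC)CC)C1 | intermediate
9 | (1R,2R,4S)-4-ethynyl-1-methylcyclohexane-1,2-diol | C#C[C@H]1CC[C@@](C)(O)[C@H](O)C1 | intermediate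
10 | (3aR,6S,7aR)-6-ethynyl-3a-methylhexahydro-1,3,2-benzodioxathiole 2-oxide (cyclic sulfite, both S-epimers) | C#C[C@H]1CC[C@@]2(C)OS(=O)O[C@@H]2C1 | intermediate
11 | (3aR,6S,7aR)-6-ethynyl-3a-methylhexahydro-1,3,2-benzodioxathiole 2,2-dioxide (cyclic sulfate) | C#C[C@H]1CC[C@@]2(C)OS(=O)(=O)O[C@@H]2C1 | intermediate
12 | lithium (1R,2S,4S)-2-bromo-4-ethynyl-1-methylcyclohexyl sulfate | C#C[C@H]1CC[C@@](C)(OS(=O)(=O)[O-])[C@@H](Br)C1.[Li+] | intermediate
13 | (1R,2S,4S)-2-bromo-4-ethynyl-1-methylcyclohexan-1-ol | C#C[C@H]1CC[C@@](C)(O)[C@@H](Br)C1 | intermediate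
14 | dimethylaluminium alkoxide of (1R,2S,4S)-2-bromo-4-[(E)-1-(dimethylalumanyl)prop-1-en-2-yl]-1-methylcyclohexan-1-ol | C/C(=C\[Al](C)C)[C@H]1CC[C@@](C)(O[Al](C)C)[C@@H](Br)C1 | intermediate
15 | (1R,2S,4S)-2-bromo-4-[(1E)-1-iodoprop-1-en-2-yl]-1-methylcyclohexan-1-ol | C/C(=C\I)[C@H]1CC[C@@](C)(O)[C@@H](Br)C1 | intermediate
16 | (R)-(−)-linalool, (3R)-3,7-dimethylocta-1,6-dien-3-ol | C=C[C@](C)(O)CCC=C(C)C | starting material
17 | (3S,6R)-3-bromo-6-ethenyl-2,2,6-trimethyloxane (Br trans to vinyl) | C=C[C@@]1(C)CC[C@H](Br)C(C)(C)O1 | intermediate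
18 | (1R,2S,4S)-2-bromo-4-[(2E,4E)-5-[(2R,5S)-5-bromo-2,6,6-trimethyloxan-2-yl]penta-2,4-dien-2-yl]-1-methylcyclohexan-1-ol | C/C(=C\C=C\[C@@]1(C)CC[C@H](Br)C(C)(C)O1)[C@H]1CC[C@@](C)(O)[C@@H](Br)C1 | target

## Step count and risks

Total step count: 9. Longest linear sequence: 8 (steps 1–7, then step 9); step 8 is the one-step side branch.

**Step 6 (cyclic sulfate opening and sulfate hydrolysis).** C2 is flanked by a fully substituted carbon and the incoming bromide is syn-axial to the ethynyl group, so bromide may open at the tertiary carbon instead, or the tertiary sulfate may ionise during hydrolysis. The fallback sets out from 9 and comes back at 13, and replaces the sulfur electrophile by a carbon one. Diol 9 is heated with trimethyl orthoacetate and PPTS to give (3aR,6S,7aR)-6-ethynyl-2-methoxy-2,3a-dimethylhexahydro-1,3-benzodioxole F1. Acetyl bromide converts F1 into the 1,3-dioxolan-2-ylium ion, which bromide opens at the secondary carbon with inversion (Kolb–Sharpless acetoxy-bromide protocol) to give (1R,2S,4S)-2-bromo-4-ethynyl-1-methylcyclohexyl acetate F2. DIBAL-H at −78 °C removes the acetate and delivers 13, with no sulfate ester to hydrolyse.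

**Step 8 (bromoetherification).** The new C3 centre forms about 1:1 and some 5-exo product is expected, so the yield of 17 is capped near 35–40 %. The fallback sets out from 16 and comes back at 17, and fixes C3 by reagent control. Shi epoxidation of the trisubstituted alkene of 16 with the L-fructose-derived (ent-Shi) ketone and Oxone gives (3R)-5-[(2S)-3,3-dimethyloxiran-2-yl]-3-methylpent-1-en-3-ol F3. CSA closes it 5-exo with inversion at the epoxide CH to give 2-[(2R,5R)-5-ethenyl-5-methyloxolan-2-yl]propan-2-ol F4. Tf2O with 2,6-di-tert-butyl-4-methylpyridine at −78 °C, then n-Bu4NBr, ionises the tertiary alcohol with participation of the ring oxygen. Bromide opens the bicyclic oxonium ion at the secondary carbon (second inversion, Nakata-type oxolane to oxane ring expansion) and gives 17 with C3 fixed as S.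

**Step 9 (Heck coupling).** The alkene of 17 is hindered and sits next to an ether carbon, so slow insertion, β-alkoxide elimination or diene isomerisation could erode the yield. The fallback sets out from 17 (and uses 15) and comes back at 18, switching to a two-component cross-coupling. Ozonolysis of 17 (O3; Me2S) gives (2R,5S)-5-bromo-2,6,6-trimethyloxane-2-carbaldehyde F5. Takai–Utimoto-type boryl olefination (Cl2CHBpin, CrCl2, LiI, THF) gives 2-[(E)-2-[(2R,5S)-5-bromo-2,6,6-trimethyloxan-2-yl]ethenyl]-4,4,5,5-tetramethyl-1,3,2-dioxaborolane F6. Suzuki–Miyaura coupling of F6 with 15 (Pd(PPh3)4, aq K3PO4, THF, 40 °C) gives 18.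

## Further compounds

F1 | step 6 | (3aR,6S,7aR)-6-ethynyl-2-methoxy-2,3a-dimethylhexahydro-1,3-benzodioxole | C#C[C@H]1CC[C@@]2(C)OC(C)(OC)O[C@@H]2C1
F2 | step 6 | (1R,2S,4S)-2-bromo-4-ethynyl-1-methylcyclohexyl acetate | C#C[C@H]1CC[C@@](C)(OC(C)=O)[C@@H](Br)C1
F3 | step 8 | (3R)-5-[(2S)-3,3-dimethyloxiran-2-yl]-3-methylpent-1-en-3-ol | C=C[C@](C)(O)CC[C@@H]1OC1(C)C
F4 | step 8 | 2-[(2R,5R)-5-ethenyl-5-methyloxolan-2-yl]propan-2-ol | C=C[C@@]1(C)CC[C@H](C(C)(C)O)O1
F5 | step 9 | (2R,5S)-5-bromo-2,6,6-trimethyloxane-2-carbaldehyde | O=C[C@@]1(C)CC[C@H](Br)C(C)(C)O1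
F6 | step 9 | 2-[(E)-2-[(2R,5S)-5-bromo-2,6,6-trimethyloxan-2-yl]ethenyl]-4,4,5,5-tetramethyl-1,3,2-dioxaborolane | CC1(C)OB(/C=C/[C@@]2(C)CC[C@H](Br)C(C)(C)O2)OC1(C)C
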